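**Retrosynthetic overview**
1. The trans-decalin C1–C10 (rings A/B) with stereocentres C5, C9 and C10 and the exocyclic C8=C17 methylene next to C7 is read as the product of an allylsilane-terminated polyene bicyclisation. C4–C5 and C9–C10 are cut last, back to an acyclic E,E-triene chain on the finished core, with a C7 silyl ether as control element.
2. Core ring D (methoxy-enedione) is cut by a sulfonylbutenolide Michael–Dieckmann annulation from a 2-(cyclohexa-1,4-dienyl)chromone, so that both ring-fusion carbons form anti to the C11 chain.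
3. The chromone pyranone ring comes from a Claisen/cyclodehydration, and ring C (the cyclohexadiene carbon bearing C11) from a catalytic enantioselective Diels–Alder of the acyclic silyl pentaene with a propioloyl pyrazole.
4. The pentaene comes from isoprenol, silylpropyne, Me3Al and oxirane (C1–C7), a propargyl sulfolene (C8, C9, C11 and the masked diene) and Me3SiCH2MgCl (C17); C7 is set by asymmetric alkynylation.
5. Ring order: ring C, pyranone ring, ring D, then rings A and B together; the chromone benzene ring is bought.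

Key step: step 20

Remark: drimane numbering (C1–C11, C17) is used for the terpenoid part and 4a,5,8,8a-tetrahydronaphthalene-1,4-dione numbering for the core; for the chiral ligands of steps 8 and 14 the antipode that gives the drawn configuration is meant; 15–17 are mixtures of two epimers at the sulfolene carbon, which disappears in step 10; "SC" is the side chain (2Z,4S,6E)-4-[(tert-butyldimethylsilyl)oxy]-7,11-dimethyl-3-[(trimethylsilyl)methyl]dodeca-2,6,11-trien-1-yl.

**Step 1**
Reactants: 1 3-methylbut-3-en-1-ol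
Product: 2 4-iodo-2-methylbut-1-ene
Conditions: PPh3, I2, imidazole, CH2Cl2, 0 °C to rt
Reagents that add atoms: iodine, II
Why: Appel-type iodination of an unhindered primary alcohol through the alkoxyphosphonium salt should leave the 1,1-disubstituted alkene untouched.

**Step 2**
Reactants: 2 4-iodo-2-methylbut-1-ene; 3 trimethyl(prop-1-yn-1-yl)silane
Product: 4 trimethyl(6-methylhept-6-en-1-yn-1-yl)silane
Conditions: 3, n-BuLi, THF, −78 to −20 °C; then 2, −78 °C to rt
Reagents that add atoms: none
Why: Lithiated 1-silylpropyne should be alkylated at its propargylic carbon by the primary iodide (SN2), which brings in C1, C10 and C5 as a protected terminal alkyne.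

**Step 3**
Reactants: 4 trimethyl(6-methylhept-6-en-1-yn-1-yl)silane
Product: 5 6-methylhept-6-en-1-yne
Conditions: K2CO3 (cat.), MeOH, rt
Reagents that add atoms: none
Why: Base-catalysed methanolysis of the C(sp)–Si bond frees the terminal alkyne.

**Step 4**
Reactants: 5 6-methylhept-6-en-1-yne; 6 oxirane
Product: 9 (3E)-4,8-dimethylnona-3,8-dien-1-ol, via alkenyldimethylalane 7 (not isolated), via lithium alkenylaluminate 8 (not isolated)
Conditions: Me3Al, Cp2ZrCl2 (25 mol%), CH2Cl2, 0 °C to rt; evaporate; n-BuLi, hexane/THF, −30 °C; 6, −30 °C to rt; aq. HCl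
Reagents that add atoms: trimethylaluminium, C[Al](C)C
Why: Zirconium-catalysed syn-carboalumination (Negishi) puts methyl on C10 and aluminium on C5, which fixes the E geometry of C5=C10, and the derived ate complex should open oxirane with retention at the alkenyl carbon.

**Step 5**
Reactants: 9 (3E)-4,8-dimethylnona-3,8-dien-1-ol
Product: 10 (3E)-4,8-dimethylnona-3,8-dienal
Conditions: Dess–Martin periodinane, NaHCO3, CH2Cl2, 0 °C; used crude
Reagents that add atoms: none
Why: Buffered Dess–Martin oxidation is neutral enough to give the β,γ-unsaturated aldehyde without shifting the alkene into conjugation.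

**Step 6**
Reactants: 11 3-methyl-2,5-dihydrothiophene 1,1-dioxide; 12 (3-bromoprop-1-yn-1-yl)trimethylsilane
Product: 13 3-methyl-2-[3-(trimethylsilyl)prop-2-yn-1-yl]-2,5-dihydrothiophene 1,1-dioxide (racemic)
Conditions: LiHMDS added to 11 and 12, THF/DMPU, −78 °C
Reagents that add atoms: none
Why: α-Alkylation of the sulfolene anion in the presence of the electrophile should occur at C2 next to the methyl-bearing carbon, because that allylic anion keeps its charge off the substituted terminus.

**Step 7**
Reactants: 13 silylated propargyl sulfolene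
Product: 14 3-methyl-2-(prop-2-yn-1-yl)-2,5-dihydrothiophene 1,1-dioxide (racemic)
Conditions: TBAF, AcOH, THF, 0 °C
Reagents that add atoms: none
Why: Buffered fluoride protodesilylation of the alkynylsilane avoids base-induced isomerisation of the 3-sulfolene.

**Step 8**
Reactants: 10 (3E)-4,8-dimethylnona-3,8-dienal; 14 propargyl sulfolene
Product: 15 2-[(4S,6E)-4-hydroxy-7,11-dimethyldodeca-6,11-dien-2-yn-1-yl]-3-methyl-2,5-dihydrothiophene 1,1-dioxide
Conditions: 14 (2 equiv), Me2Zn, ProPhenol ligand (20 mol%), Ph3P=O (40 mol%), toluene, 0 °C; then 10, 4 °C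
Reagents that add atoms: none
Why: Zinc–ProPhenol catalysed enantioselective alkynylation should deliver the alkynylzinc to one aldehyde face inside the dinuclear zinc complex and set C7 as S, under conditions too weakly basic to move the β,γ-alkene.

**Step 9**
Reactants: 15 propargylic alcohol
Product: 17 2-[(2Z,4S,6E)-4-hydroxy-3-iodo-7,11-dimethyldodeca-2,6,11-trien-1-yl]-3-methyl-2,5-dihydrothiophene 1,1-dioxide, via alkenylstannane 16 (not isolated)
Conditions: Bu3SnH, [Cp*RuCl]4 (2.5 mol%), CH2Cl2, rt; then I2, 0 °C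
Reagents that add atoms: iodine, II
Why: Hydroxyl-directed ruthenium-catalysed trans-hydrostannation should place tin on C8 next to the carbinol and hydrogen anti on C9, so that C7 and C11 become trans, and iododestannylation keeps that geometry.

**Step 10**
Reactants: 17 iodo sulfolene
Product: 18 (3E,6Z,8S,10E)-7-iodo-3,11,15-trimethylhexadeca-1,3,6,10,15-pentaen-8-ol
Conditions: toluene, pyridine (2 equiv), 110 °C
Reagents that add atoms: none
Why: Cheletropic (disrotatory) loss of SO2 from the 2-substituted 3-sulfolene should give the E-diene, since the substituent turns outward.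

**Step 11**
Reactants: 18 iodo pentaenol
Product: 19 (3E,6Z,8S,10E)-3,11,15-trimethyl-7-[(trimethylsilyl)methyl]hexadeca-1,3,6,10,15-pentaen-8-ol
Conditions: Me3SiCH2MgCl (3 equiv), Pd(PPh3)4 (5 mol%), THF, rt
Reagents that add atoms: (trimethylsilyl)methylmagnesium chloride, C[Si](C)(C)C[Mg]Cl
Why: Kumada coupling of the alkenyl iodide proceeds with retention and gives the allylsilane with CH2SiMe3 on C8 cis to C11.

**Step 12**
Reactants: 19 allylsilane alcohol
Product: 20 tert-butyldimethylsilyl ether of 19 (the silyl pentaene, SC–CH=C(CH3)–CH=CH2 in the sense that C1 of SC is the diene terminus)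
Conditions: TBSOTf, 2,6-lutidine, CH2Cl2, −78 °C
Reagents that add atoms: tert-butyldimethylsilyl trifluoromethanesulfonate, CC(C)(C)[Si](C)(C)OS(=O)(=O)C(F)(F)F
Why: Silylation of the secondary allylic alcohol under buffered conditions gives the C7 control element and spares the allylsilane.

**Step 13**
Reactants: 21 prop-2-ynoic acid; 22 3,5-dimethyl-1H-pyrazole
Product: 23 1-(3,5-dimethyl-1H-pyrazol-1-yl)prop-2-yn-1-one
Conditions: DCC, CH2Cl2, 0 °C
Reagents that add atoms: none
Why: Carbodiimide-mediated N-acylation gives the activated propioloyl pyrazole, a two-point-binding alkyne dienophile.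

**Step 14**
Reactants: 20 silyl pentaene; 23 propioloyl pyrazole
Product: 24 (3,5-dimethyl-1H-pyrazol-1-yl)[(6R)-5-methyl-6-SC-cyclohexa-1,4-dien-1-yl]methanone
Conditions: Cu(NTf2)2 (10 mol%), 3-(2-naphthyl)alanine-derived amide ligand (11 mol%), MeCN/CH2Cl2, −40 °C
Reagents that add atoms: none
Why: Copper(II)-catalysed enantioselective Diels–Alder of the N,O-chelated propioloyl pyrazole should join the free diene terminus to the alkyne CH (ortho orientation, with the 2-methyl group working against it), and the ligand-shielded chelate lets only one diene face add, which sets core C5 as R where the remote C7 centre could not.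

**Step 15**
Reactants: 24 Diels–Alder adduct; 25 1-(2,6-dihydroxy-4-methoxyphenyl)ethan-1-one
Product: 27 5-hydroxy-7-methoxy-2-[(6R)-5-methyl-6-SC-cyclohexa-1,4-dien-1-yl]-4H-chromen-4-one, via diketone 26 (not isolated)
Conditions: 25 (2 equiv), LiHMDS (6 equiv), THF, −78 to −10 °C; 24, −78 to −20 °C; then AcOH, 60 °C
Reagents that add atoms: none
Why: Claisen-type C-acylation of the acetophenone polyanion by the acyl pyrazole and acid-promoted cyclodehydration of the o-hydroxyaryl 1,3-diketone (Kostanecki-type chromone synthesis) should close the pyranone ring and leave the second phenol as the chelated 5-OH.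

**Step 16**
Reactants: 27 5-hydroxychromone diene
Product: 28 5-[(tert-butyldimethylsilyl)oxy]-7-methoxy-2-[(6R)-5-methyl-6-SC-cyclohexa-1,4-dien-1-yl]-4H-chromen-4-one
Conditions: TBSOTf, 2,6-lutidine, CH2Cl2, 0 °C
Reagents that add atoms: tert-butyldimethylsilyl trifluoromethanesulfonate, CC(C)(C)[Si](C)(C)OS(=O)(=O)C(F)(F)F
Why: Silylation of the chelated phenol removes the acidic proton that would quench and deactivate the acceptor in step 19.

**Step 17**
Reactants: 29 4-methoxyfuran-2(5H)-one
Product: 30 5-bromo-4-methoxyfuran-2(5H)-one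
Conditions: NBS, AIBN (cat.), PhCF3, reflux; used crude
Reagents that add atoms: N-bromosuccinimide, O=C1CCC(=O)N1Br
Why: Wohl–Ziegler bromination should take the C5 hydrogen, which is allylic and next to the ring oxygen.

**Step 18**
Reactants: 30 5-bromo-4-methoxyfuran-2(5H)-one
Product: 31 4-methoxy-5-(phenylsulfonyl)furan-2(5H)-one
Conditions: PhSO2Na, DMF, rt
Reagents that add atoms: sodium benzenesulfinate, [Na+].[O-]S(=O)c1ccccc1
Why: S-Alkylation of the sulfinate by the acetal-like bromide gives the sulfonyl butenolide donor.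

**Step 19**
Reactants: 28 silylated chromone diene; 31 sulfonyl butenolide
Product: 33 (4aS,5R,8aR)-4a-{5-[(tert-butyldimethylsilyl)oxy]-7-methoxy-4-oxo-4H-chromen-2-yl}-2-methoxy-6-methyl-5-SC-4a,5,8,8a-tetrahydronaphthalene-1,4-dione, via 1,6-adduct 32 (not isolated)
Conditions: 31, LiHMDS (1.05 equiv), THF, −78 °C; 28 (0.8 equiv), −78 to 0 °C; AcOH quench at −40 °C
Reagents that add atoms: none
Why: Proposed new method: the lithiated sulfonyl butenolide should add 1,6 to the cyclohexadienyl CH remote from the chromone (vinylogous Michael), the chromone dienolate should then attack the lactone carbonyl through its exocyclic carbon (Dieckmann), and collapse with loss of phenylsulfinate unveils the second ketone, so ring D closes as the 2-methoxy-ene-1,4-dione; the closest known reaction types are the Hauser–Kraus (Michael–Dieckmann) annulation of sulfonyl phthalides with enones and 1,6-additions of stabilised carbanions to 2-alkenylchromones; acylation at the chromone-bearing carbon is expected anti to the neighbouring C11 chain, the tether enforces the cis ring fusion and the reversible Michael step lets the H-bearing fusion carbon follow, which sets core C4a as S and C8a as R.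

**Step 20**
Reactants: 33 acyclic precursor on the finished core
Product: 34 (4aS,5R,8aR)-4a-{5-[(tert-butyldimethylsilyl)oxy]-7-methoxy-4-oxo-4H-chromen-2-yl}-5-{[(1R,3S,4aS,8aS)-3-[(tert-butyldimethylsilyl)oxy]-5,5,8a-trimethyl-2-methylidenedecahydronaphthalen-1-yl]methyl}-2-methoxy-6-methyl-4a,5,8,8a-tetrahydronaphthalene-1,4-dione (drimane labels 5S,7S,9R,10S)
Conditions: Co(II) salen catalyst (10 mol%), N-fluoro-2,4,6-trimethylpyridinium triflate (1.5 equiv), PhSiH3 (1.5 equiv), HFIP/CH2Cl2, 0 °C, 0.01 M
Reagents that add atoms: none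
Why: Cobalt-hydride hydrogen-atom transfer to the terminal CH2 of the isopropenyl group gives the tertiary C4 radical, which is oxidised to the C4 cation (radical–polar crossover); C5=C10 then attacks C4 and the allylsilane alkene C8=C9 attacks C10, and the β-silyl cation at C8 loses Me3Si+ to leave only the exocyclic C8=C17 alkene. The closest known reaction types are metal-hydride HAT-initiated radical–polar crossover polyene cyclisations and classical allylsilane-terminated cation–olefin cyclisations. Ring A (C4–C5) and ring B (C9–C10) both close 6-endo through a chair–chair fold. The E geometry of C5=C10 gives the trans ring fusion (C5 against C10), and the C8=C9 geometry with C7 trans to C11 puts C11 equatorial at C9. The absolute sense is set by the C7 silyl ether, which should sit equatorial, because an axial C–O bond would lie syn to the C17–Si bond that must stand anti to the incoming C10 and would also withdraw electron density from the reacting π bond. The step needs HAT at the 1,1-disubstituted alkene in preference to the trisubstituted alkenes, the enedione and the chromone, which the higher HAT rate of the unhindered terminal alkene and high dilution should secure.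

**Step 21**
Reactants: 34 bis-silyl ether
Product: 35 7-hydroxy compound with free 5-OH (the (3S)-3-hydroxy analogue of 34 without both silyl groups)
Conditions: HF·pyridine, pyridine, THF, 0 °C to rt
Reagents that add atoms: none
Why: Buffered fluoride cleaves the aryl and the secondary silyl ether without base, so the epimerisable cis ring fusion and the vinylogous ester should survive.

**Step 22**
Reactants: 35 allylic alcohol
Product: 36 Dichrostachine M
Conditions: Dess–Martin periodinane, NaHCO3, CH2Cl2, 0 °C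
Reagents that add atoms: none
Why: Dess–Martin oxidation of the C7 allylic alcohol gives the C7 ketone conjugated with C8=C17 and removes the auxiliary stereocentre; the chelated phenol is not expected to react.

**Compound list**
1 | 3-methylbut-3-en-1-ol | C=C(C)CCO | starting material
2 | 4-iodo-2-methylbut-1-ene | C=C(C)CCI | intermediate
3 | trimethyl(prop-1-yn-1-yl)silane | CC#C[Si](C)(C)C | starting material
4 | trimethyl(6-methylhept-6-en-1-yn-1-yl)silane | C=C(C)CCCC#C[Si](C)(C)C | intermediate
5 | 6-methylhept-6-en-1-yne | C=C(C)CCCC#C | intermediate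
6 | oxirane | C1CO1 | starting material
7 | [(1E)-2,6-dimethylhepta-1,6-dien-1-yl]dimethylalane | C=C(C)CCC/C(C)=C/[Al](C)C | intermediate (not isolated)
8 | lithium butyl[(1E)-2,6-dimethylhepta-1,6-dien-1-yl]dimethylaluminate | [Li+].C=C(C)CCC/C(C)=C/[Al-](C)(C)CCCC | intermediate (not isolated)
9 | (3E)-4,8-dimethylnona-3,8-dien-1-ol | C=C(C)CCC/C(C)=C/CCO | intermediate
10 | (3E)-4,8-dimethylnona-3,8-dienal | C=C(C)CCC/C(C)=C/CC=O | intermediate
11 | 3-methyl-2,5-dihydrothiophene 1,1-dioxide | CC1=CCS(=O)(=O)C1 | starting material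
12 | (3-bromoprop-1-yn-1-yl)trimethylsilane | C[Si](C)(C)C#CCBr | starting material
13 | 3-methyl-2-[3-(trimethylsilyl)prop-2-yn-1-yl]-2,5-dihydrothiophene 1,1-dioxide (racemic) | CC1=CCS(=O)(=O)C1CC#C[Si](C)(C)C | intermediate
14 | 3-methyl-2-(prop-2-yn-1-yl)-2,5-dihydrothiophene 1,1-dioxide (racemic) | CC1=CCS(=O)(=O)C1CC#C | intermediate
15 | 2-[(4S,6E)-4-hydroxy-7,11-dimethyldodeca-6,11-dien-2-yn-1-yl]-3-methyl-2,5-dihydrothiophene 1,1-dioxide (both sulfolene epimers) | C=C(C)CCC/C(C)=C/C[C@H](O)C#CCC1C(C)=CCS1(=O)=O | intermediate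
16 | 2-[(2Z,4S,6E)-4-hydroxy-7,11-dimethyl-3-(tributylstannyl)dodeca-2,6,11-trien-1-yl]-3-methyl-2,5-dihydrothiophene 1,1-dioxide | C=C(C)CCC/C(C)=C/C[C@H](O)/C(=C/CC1C(C)=CCS1(=O)=O)[Sn](CCCC)(CCCC)CCCC | intermediate (not isolated)
17 | 2-[(2Z,4S,6E)-4-hydroxy-3-iodo-7,11-dimethyldodeca-2,6,11-trien-1-yl]-3-methyl-2,5-dihydrothiophene 1,1-dioxide | C=C(C)CCC/C(C)=C/C[C@H](O)/C(I)=C/CC1C(C)=CCS1(=O)=O | intermediate
18 | (3E,6Z,8S,10E)-7-iodo-3,11,15-trimethylhexadeca-1,3,6,10,15-pentaen-8-ol | C=C(C)CCC/C(C)=C/C[C@H](O)/C(I)=C/C/C=C(C)/C=C | intermediate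
19 | (3E,6Z,8S,10E)-3,11,15-trimethyl-7-[(trimethylsilyl)methyl]hexadeca-1,3,6,10,15-pentaen-8-ol | C=C(C)CCC/C(C)=C/C[C@H](O)/C(C[Si](C)(C)C)=C/C/C=C(C)/C=C | intermediate
20 | tert-butyldimethyl{[(3E,6Z,8S,10E)-3,11,15-trimethyl-7-[(trimethylsilyl)methyl]hexadeca-1,3,6,10,15-pentaen-8-yl]oxy}silane | C=C(C)CCC/C(C)=C/C[C@H](O[Si](C)(C)C(C)(C)C)/C(C[Si](C)(C)C)=C/C/C=C(C)/C=C | intermediate
21 | prop-2-ynoic acid | C#CC(=O)O | starting material
22 | 3,5-dimethyl-1H-pyrazole | Cc1cc(C)[nH]n1 | starting material
23 | 1-(3,5-dimethyl-1H-pyrazol-1-yl)prop-2-yn-1-one | C#CC(=O)n1nc(C)cc1C | intermediate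
24 | (3,5-dimethyl-1H-pyrazol-1-yl)[(6R)-5-methyl-6-SC-cyclohexa-1,4-dien-1-yl]methanone | C=C(C)CCC/C(C)=C/C[C@H](O[Si](C)(C)C(C)(C)C)/C(C[Si](C)(C)C)=C/C[C@@H]1C(C)=CCC=C1C(=O)n1nc(C)cc1C | intermediate
25 | 1-(2,6-dihydroxy-4-methoxyphenyl)ethan-1-one | CC(=O)c1c(O)cc(OC)cc1O | starting material
26 | 1-(2,6-dihydroxy-4-methoxyphenyl)-3-[(6R)-5-methyl-6-SC-cyclohexa-1,4-dien-1-yl]propane-1,3-dione | C=C(C)CCC/C(C)=C/C[C@H](O[Si](C)(C)C(C)(C)C)/C(C[Si](C)(C)C)=C/C[C@@H]1C(C)=CCC=C1C(=O)CC(=O)c1c(O)cc(OC)cc1O | intermediate (not isolated)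
27 | 5-hydroxy-7-methoxy-2-[(6R)-5-methyl-6-SC-cyclohexa-1,4-dien-1-yl]-4H-chromen-4-one | C=C(C)CCC/C(C)=C/C[C@H](O[Si](C)(C)C(C)(C)C)/C(C[Si](C)(C)C)=C/C[C@@H]1C(C)=CCC=C1c1cc(=O)c2c(O)cc(OC)cc2o1 | intermediate
28 | 5-[(tert-butyldimethylsilyl)oxy]-7-methoxy-2-[(6R)-5-methyl-6-SC-cyclohexa-1,4-dien-1-yl]-4H-chromen-4-one | C=C(C)CCC/C(C)=C/C[C@H](O[Si](C)(C)C(C)(C)C)/C(C[Si](C)(C)C)=C/C[C@@H]1C(C)=CCC=C1c1cc(=O)c2c(O[Si](C)(C)C(C)(C)C)cc(OC)cc2o1 | intermediate
29 | 4-methoxyfuran-2(5H)-one (methyl tetronate) | COC1=CC(=O)OC1 | starting material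
30 | 5-bromo-4-methoxyfuran-2(5H)-one | COC1=CC(=O)OC1Br | intermediate
31 | 4-methoxy-5-(phenylsulfonyl)furan-2(5H)-one | COC1=CC(=O)OC1S(=O)(=O)c1ccccc1 | intermediate
32 | 1,6-adduct of 31 to 28 (present as its lithium dienolate; new centres not specified) | C=C(C)CCC/C(C)=C/C[C@H](O[Si](C)(C)C(C)(C)C)/C(C[Si](C)(C)C)=C/C[C@@H]1C(C)=CCC(C2(OC(=O)C=C2OC)S(=O)(=O)c2ccccc2)C1c1cc(=O)c2c(O[Si](C)(C)C(C)(C)C)cc(OC)cc2o1 | intermediate (not isolated)
33 | (4aS,5R,8aR)-4a-{5-[(tert-butyldimethylsilyl)oxy]-7-methoxy-4-oxo-4H-chromen-2-yl}-2-methoxy-6-methyl-5-SC-4a,5,8,8a-tetrahydronaphthalene-1,4-dione | C=C(C)CCC/C(C)=C/C[C@H](O[Si](C)(C)C(C)(C)C)/C(C[Si](C)(C)C)=C/C[C@@H]1C(C)=CC[C@H]2C(=O)C(OC)=CC(=O)[C@@]12c1cc(=O)c2c(O[Si](C)(C)C(C)(C)C)cc(OC)cc2o1 | intermediate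
34 | key-step product, C7 and 5-O silyl ethers (drimane 5S,7S,9R,10S; core 4aS,5R,8aR) | C=C1[C@@H](O[Si](C)(C)C(C)(C)C)C[C@H]2C(C)(C)CCC[C@]2(C)[C@H]1C[C@@H]1C(C)=CC[C@H]2C(=O)C(OC)=CC(=O)[C@@]12c1cc(=O)c2c(O[Si](C)(C)C(C)(C)C)cc(OC)cc2o1 | intermediate
35 | (7S)-7-hydroxy compound with free 5-OH | C=C1[C@@H](O)C[C@H]2C(C)(C)CCC[C@]2(C)[C@H]1C[C@@H]1C(C)=CC[C@H]2C(=O)C(OC)=CC(=O)[C@@]12c1cc(=O)c2c(O)cc(OC)cc2o1 | intermediate
36 | Dichrostachine M | C=C1C(=O)C[C@H]2C(C)(C)CCC[C@]2(C)[C@H]1C[C@@H]1C(C)=CC[C@H]2C(=O)C(OC)=CC(=O)[C@@]12c1cc(=O)c2c(O)cc(OC)cc2o1 | target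

**Step count**
Total: 22 steps. Longest linear sequence: 17 steps (1–5, 8–12, 14–16, 19–22).

**Steps most likely to fail**

1. Step 19 (Proposed new method). The stabilised furanolate may add reversibly without the ring closing, the dienolate may be protonated or react through the chromone C3 instead of forming the hindered quaternary centre, and proton transfer from the doubly allylic CH2 may lead to aromatisation of the cyclohexadiene. The fallback uses a quinone Diels–Alder; it sets out from 25 and 20 and comes back at 33. Acetophenone 25 would be acylated as its polyanion with 2,4,5-trimethoxybenzoyl chloride and cyclised with acid to 5-hydroxy-7-methoxy-2-(2,4,5-trimethoxyphenyl)-4H-chromen-4-one F1. Ceric ammonium nitrate would oxidise F1 to 2-(5-hydroxy-7-methoxy-4-oxo-4H-chromen-2-yl)-5-methoxycyclohexa-2,5-diene-1,4-dione F2, which would be silylated to its 5-O-tert-butyldimethylsilyl ether F3. A thermal Diels–Alder of F3 with pentaene 20 closes rings C and D in one step, but 33 would then form next to endo and facial isomers and would have to be separated from them.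

2. Step 20 (key step). The C4 radical or cation may be intercepted before both rings close (reduction, elimination back to alkenes, capture by fluoride or solvent), hydrogen-atom transfer may also reach the other alkenes or the enedione, and the fold with an axial silyl ether may compete. The fallback separates radical generation from the cationic cascade; it sets out from 33 and comes back at 34. Markovnikov hydrochlorination by HAT (cobalt salen catalyst, TsCl, PhSiH3) would give the tertiary chloride F4, and silver triflate with 2,6-di-tert-butylpyridine in CH2Cl2 at −40 °C would ionise it to the C4 cation, which closes both rings with allylsilane termination.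

3. Step 15. The strongly basic polyanion may deprotonate the dienoyl unit at its γ-position, after which the double bonds move into conjugation and the ring oxidises to the arene; the acidic cyclodehydration may also protodesilylate the allylsilane. The fallback is a neutral intramolecular Wittig chromone synthesis; it sets out from 25 and 24 and comes back at 27. α-Bromination of 25 with CuBr2 would give 2-bromo-1-(2,6-dihydroxy-4-methoxyphenyl)ethan-1-one F5, PPh3 the phosphonium bromide F6, and Na2CO3 the stabilised ylide F7. Ylide F7 would be O-acylated by acyl pyrazole 24 (DMAP) to the aryl ester ylide F8, and heating in toluene closes the pyranone ring by olefination of the ester carbonyl to give 27 without a strong base.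

**Further compounds**
F1 | step 19 | 5-hydroxy-7-methoxy-2-(2,4,5-trimethoxyphenyl)-4H-chromen-4-one | COc1cc(OC)c(OC)cc1-c1cc(=O)c2c(O)cc(OC)cc2o1
F2 | step 19 | 2-(5-hydroxy-7-methoxy-4-oxo-4H-chromen-2-yl)-5-methoxycyclohexa-2,5-diene-1,4-dione | COC1=CC(=O)C(=CC1=O)c1cc(=O)c2c(O)cc(OC)cc2o1
F3 | step 19 | 2-{5-[(tert-butyldimethylsilyl)oxy]-7-methoxy-4-oxo-4H-chromen-2-yl}-5-methoxycyclohexa-2,5-diene-1,4-dione | COC1=CC(=O)C(=CC1=O)c1cc(=O)c2c(O[Si](C)(C)C(C)(C)C)cc(OC)cc2o1
F4 | step 20 | tertiary C4 chloride of 33 (HCl added across the isopropenyl group) | CC(C)(Cl)CCC/C(C)=C/C[C@H](O[Si](C)(C)C(C)(C)C)/C(C[Si](C)(C)C)=C/C[C@@H]1C(C)=CC[C@H]2C(=O)C(OC)=CC(=O)[C@@]12c1cc(=O)c2c(O[Si](C)(C)C(C)(C)C)cc(OC)cc2o1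
F5 | step 15 | 2-bromo-1-(2,6-dihydroxy-4-methoxyphenyl)ethan-1-one | O=C(CBr)c1c(O)cc(OC)cc1O
F6 | step 15 | [2-(2,6-dihydroxy-4-methoxyphenyl)-2-oxoethyl]triphenylphosphonium bromide | [Br-].O=C(C[P+](c1ccccc1)(c1ccccc1)c1ccccc1)c1c(O)cc(OC)cc1O
F7 | step 15 | 1-(2,6-dihydroxy-4-methoxyphenyl)-2-(triphenyl-λ5-phosphanylidene)ethan-1-one | O=C(C=P(c1ccccc1)(c1ccccc1)c1ccccc1)c1c(O)cc(OC)cc1O
F8 | step 15 | 3-hydroxy-5-methoxy-2-[(triphenyl-λ5-phosphanylidene)acetyl]phenyl (6R)-5-methyl-6-SC-cyclohexa-1,4-diene-1-carboxylate | C=C(C)CCC/C(C)=C/C[C@H](O[Si](C)(C)C(C)(C)C)/C(C[Si](C)(C)C)=C/C[C@@H]1C(C)=CCC=C1C(=O)Oc1cc(OC)cc(O)c1C(=O)C=P(c1ccccc1)(c1ccccc1)c1ccccc1
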